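## The problem

The target 37 is a 6,7-seco-ent-kauranoid of the spirolactone type. Ring A is spiro-joined at C10 to a δ-lactone (C10, C20, O, C7, C8, C9). The lactone is cis-fused through C8–C9 to ring C, and ring C carries the C15–C16 bridge of a bicyclo[3.2.1]octane with an α-methylene ketone. There are seven stereocentres (C1, C4, C5, C10, C9, C8, C13), and the two quaternary carbons C8 and C10 are separated only by C9. C13 follows from C8 once the bridge is closed, and C1 can be set by reagent approach to a ketone. C5, C10 and C9 cannot be relayed across single bonds and have to be fixed together by a ring. The enone, the two acetates beside one free primary alcohol on C4, and a lactone that can move to a free C1 oxygen exclude strong base or nucleophiles late in the route. C5 is also at risk whenever C6 is a carbonyl group. The enabling feature is that C6 (CH2OAc) and C7 (lactone carbonyl) are the two ends of a broken bond. If they are joined, C5, C6, C7, C8, C9, C10 form a ring B that is cis-fused to ring A, with H5, H9 and C20 on one face. That cis-octalone is what an oxy-Cope rearrangement of a 2-alkenylbicyclo[2.2.2]oct-5-en-2-ol delivers, with C7 as carbinol carbon, C8=C9 as the alkenyl group and C1=C10 as the bicyclic alkene.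

## Retrosynthesis

**C15 ketone and C19 hydroxyl (37 ← 36 ← 34).** The enone is the most fragile group and is made last: the C15 carbonyl comes from allylic oxidation of the exocyclic alkene of 34 through the alcohol 35, and the C19 silyl ether of 36 is removed in the final step. No C–C bond is cut. This is preferred over carrying a C15 oxygen through the route, because every earlier step then sees only an unfunctionalised alkene. The forward reactions must oxidise C15 and not C13, and must spare two acetates and a lactone.

**C6–C7 (34 ← 32 ← 31).** Retrosynthetically C6 is bonded to C7: the lactone carbonyl and the C6 aldehyde of 32 are the two halves of the α-hydroxy ketone 31, in which ring B is intact. An oxidative cut of a ketol gives exactly the two oxidation levels required (acid at C7, aldehyde at C6). A diketone or diol cleavage would give equal levels that cannot be told apart next to the C20 hydroxyl. The precursor 31 is a cis-fused tetracycle, in which C5, C10 and C9 are held by a ring. The forward step needs the C20 hydroxyl to capture the C7 acyl group and the C1 oxygen to be already acetylated.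

**Adjustment of C6 and C1 (31 ← 28 ← 27 ← 26 ← 24 ← 23).** The C6 hydroxyl comes from the enol silane 28 of the C6-methylene ketone 27, and 27 from the dimethyl ketal 26 by reductive loss of both methoxy groups. The C1 acetate comes from the C1 ketone 24, which is the hydrolysed enol ether of 23. The ketal is kept until C1 has been reduced for three reasons: it blocks C6 during C8 alkylation, it removes abstractable hydrogen next to the radical centre, and it makes the C7 ketone too hindered for hydride so that C1 can be reduced alone. The C1 ketone is reduced while ring B still exists, because the cis-fused bicycle gives a clear convex face.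

**Ring D (23 ← 22 ← 19 + 20).** C13–C16 is cut first, as a 5-exo vinyl radical closure onto the ring C alkene. Then C8–C15 is cut, as alkylation of the C7 enolate with the three-carbon unit 20. Both bonds use functionality that the key step leaves behind (the enol silane and the C12=C13 alkene), so no extra handles are needed. The alkylation must put C15 on the face of H9.

**C9–C10 and ring B, the key cut (19 ← 16).** The silyl enol ether 19 is the oxy-Cope product of the carbinol 16. The cut removes ring B, the spiro-type quaternary centre C10 and the C9 stereocentre in one step. It leaves a bicyclo[2.2.2]octenol whose stereocentres (C4, C5) come from a cycloaddition. No neighbouring cut (C10–C20, C8–C9, C5–C10) removes two hindered centres with a built-in stereochemical link. The forward reaction requires the dienyl group syn to the enol ether bridge.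

**C7–C8 and the C4 side chain (16 ← 15 ← 14 ← 11 + 4; 4 ← 3 ← 1 + 2).** The dienyl group is added to the ketone 11 as an organocerium reagent made from the iodide 4. The ester of 14 is reduced (15) and silylated (16) before the key step, when it is the only carbonyl group. The iodide 4 comes from the boronate 3, the cycloadduct of 1 and 2. The cyclohexa-1,4-diene is chosen over a cyclohexene because its second alkene ends up as C12=C13, where ring D needs it.

**The bicyclic core (11 ← 10 ← 7 + 8; 7 ← 6 ← 5).** C2–C3 and C4–C5 are cut in a Diels–Alder reaction between methacrylate 8 and the o-quinone monoketal 9, generated from phenol 7. The racemic adduct 10 is resolved to 11. The starting material is the aromatic aldehyde 5, whose substituents map onto C1 (OMe), C6 (OMe), C7 (OH) and C20 (CHO). The cycloaddition must place the quaternary carbon next to C5 and the ester endo.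

## Roads not taken

Alternative 1: The cut is C13–C16, made last on the finished spirolactone. A tert-butyl β-keto ester chain on C8 is oxidised by Mn(OAc)3 with Cu(OAc)2 to the C16 radical; this adds to C13 of a ring C alkene, and oxidation of the C12 radical gives A1.
- Merits: ring D closes with C15 already a ketone and C16 activated for methylenation, so no allylic oxidation is needed; lactone and acetates tolerate the conditions.
- Weak points: dicarbonyl radicals often close 6-endo on 1,2-disubstituted cyclohexenes, which would give a bicyclo[2.2.2]octane. The C11–C12 alkene left by the oxidative termination must be hydrogenated without touching a later exocyclic methylene. The cut concerns ring D only, so C10, C9 and C8 must already be in place.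
- Comparison: for ring D alone this road is at least as good as the chosen one (one C–C step fewer, oxidation state in place). The chosen plan offers a vinyl radical closure whose 5-exo course is not in doubt, and it also makes C9–C10, which this alternative leaves unsolved.

Alternative 2: The cut is C10–C20. A ring A enone with hydrogen on C10 carries the C7 acid as its chloromethyl ester; KN(SiMe3)2 forms the C10 enolate, which displaces chloride to close the lactone and create the spiro centre in A2.
- Merits: lactone, C20 and the quaternary C10 appear in one late step. No temporary ring is excised, which saves the operations the chosen plan spends on C6 and C7 (steps 16 to 20).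
- Weak points: the tether hangs from C9, which lies in the enolate plane, so both faces of C10 are within reach and the relation to C5 rests on conformational bias only. The chloromethyl ester is exposed to a strong base. The C9–C10 bond between two crowded carbons must be made earlier by other means.
- Comparison: this road is more convergent and shorter after its key step. The chosen plan fixes C5, C10 and C9 together in one pericyclic transition state, which this road cannot guarantee.

Alternative 3: The cut is C8–C14 and C9–C11, i.e. ring C. A 3-acetyl-5,6-dihydropyran-2-one spiro-fused to ring A reacts with a butadienyl(dimethyl)silyl ether on the C6 oxygen in an intramolecular Diels–Alder reaction to give A3.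
- Merits: ring C, the quaternary C8 and C9 form in one step on the finished lactone; the tether from C6 selects the alkene face; the acetyl group supplies C15 and C16.
- Weak points: the dienophile carbon C9 is neopentyl (next to C10), and 1-silyl dienes are poor dienes. A seven-membered siloxane is formed. C10 must be set relative to C5 beforehand, and the silicon on C11 and the C13–C16 bond still need several steps.
- Comparison: like Alternative 2 it avoids the excision of ring B, which is a real saving. The chosen plan relies on a rearrangement with close precedent and a forced cis outcome, and pays about five steps for the temporary ring.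

Key step: step 10

Remarks on the chemistry: atoms keep the target numbering throughout (C18 is the methyl and C19 the oxygenated carbon on C4). The racemate 10 is written as the SMILES of both enantiomers joined by a dot. The configurations drawn at C6 in 29–31 and at C15 in 35 are the expected ones; both centres are destroyed in steps 19 and 23, so their epimers would converge.

Step 1
Reactants: 1 buta-1,3-diene; 2 2-ethynyl-4,4,5,5-tetramethyl-1,3,2-dioxaborolane
Product: 3 2-(cyclohexa-1,4-dien-1-yl)-4,4,5,5-tetramethyl-1,3,2-dioxaborolane
Conditions: CoBr2(dppe) (5 mol %; dppe = 1,2-bis(diphenylphosphino)ethane), Zn, ZnI2, CH2Cl2, rt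
Reagents that add atoms: none
Why: Cobalt-catalysed [4+2] cycloaddition of an alkynylboronate with a 1,3-diene (a neutral Diels–Alder reaction through a low-valent cobalt–diphosphine complex) should give the 1,4-diene with boron on the new double bond at room temperature; no stereocentre is formed.

Step 2
Reactants: 3 2-(cyclohexa-1,4-dien-1-yl)-4,4,5,5-tetramethyl-1,3,2-dioxaborolane
Product: 4 1-iodocyclohexa-1,4-diene
Conditions: aq. NaOH, then I2, THF, 0 °C, dark
Reagents that add atoms: iodine, II
Why: Iododeboronation of an alkenyl pinacol boronate through its hydroxy ate complex (ipso substitution by iodine) is a standard route to alkenyl iodides; the boron-bearing double bond is the more nucleophilic one, so the isolated ring alkene should be spared at 0 °C.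

Step 3
Reactants: 5 4-hydroxy-2,5-dimethoxybenzaldehyde
Product: 6 4-(hydroxymethyl)-2,5-dimethoxyphenol
Conditions: NaBH4, MeOH, 0 °C
Reagents that add atoms: none
Why: Borohydride reduction of an aryl aldehyde; the phenol needs no protection.

Step 4
Reactants: 6 4-(hydroxymethyl)-2,5-dimethoxyphenol
Product: 7 4-[(tert-butyldimethylsilyloxy)methyl]-2,5-dimethoxyphenol
Conditions: t-BuMe2SiCl (1.05 equiv), imidazole, DMF, 0 °C
Reagents that add atoms: tert-butyldimethylsilyl chloride, C[Si](C)(Cl)C(C)(C)C
Why: Silylation with imidazole should take the primary benzylic hydroxyl in preference to the less nucleophilic phenol when one equivalent of chlorosilane is used at 0 °C.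

Step 5
Reactants: 7 4-[(tert-butyldimethylsilyloxy)methyl]-2,5-dimethoxyphenol; 8 methyl methacrylate
Product: 10 racemic methyl 6-[(tert-butyldimethylsilyloxy)methyl]-5,7,7-trimethoxy-2-methyl-8-oxobicyclo[2.2.2]oct-5-ene-2-carboxylate (ester on the side of the enol ether bridge), via masked o-benzoquinone 9 (not isolated)
Conditions: PhI(OAc)2, MeOH, 8 (10 equiv), 0 °C to rt, then 60 °C
Reagents that add atoms: methanol, CO
Why: Oxidative dearomatisation of a 2-methoxyphenol in methanol gives the o-quinone monoketal 9 (methanol adds at the methoxy-bearing carbon), which is trapped in situ in a Diels–Alder reaction. C2 of 9 is the α-carbon of a vinylogous ester and the nucleophilic end of a 2-methoxydiene, so it should bond to the CH2 of the methacrylate, and endo addition puts the ester on the side of the new enol ether bridge and the methyl toward the ketal bridge, which fixes C4 relative to C5; both enantiomers form.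

Step 6
Reactants: 10 racemic bicyclo[2.2.2]octenone ester
Product: 11 methyl 6-[(tert-butyldimethylsilyloxy)methyl]-5,7,7-trimethoxy-2-methyl-8-oxobicyclo[2.2.2]oct-5-ene-2-carboxylate, single enantiomer with the C4 and C5 configuration of the target
Conditions: preparative supercritical-fluid chromatography, amylose tris(3,5-dimethylphenylcarbamate) phase, CO2/2-propanol
Reagents that add atoms: none
Why: Resolution on a chiral stationary phase at the first chiral intermediate, a rigid ketone with ester and ketal groups for chiral recognition; the absolute configuration would be confirmed later by crystallography of a crystalline intermediate.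

Step 7
Reactants: 4 1-iodocyclohexa-1,4-diene; 11 resolved bicyclo[2.2.2]octenone ester
Product: 14 methyl ester of the tertiary carbinol bearing the cyclohexa-1,4-dienyl group on C7 syn to the C1=C10 enol ether bridge, via dienyllithium 12 (not isolated), via dienylcerium dichloride 13 (not isolated)
Conditions: 4, t-BuLi (2 equiv), Et2O, −78 °C; CeCl3, THF, −78 °C; then 11, −78 to −40 °C; aq. NH4Cl
Reagents that add atoms: none
Why: Iodine–lithium exchange at −78 °C is faster than proton transfer from the doubly allylic CH2 groups, and the derived organocerium reagent adds to the hindered, non-enolisable ketone without touching the neopentyl ester. Attack from the face of the enol ether bridge (the C3 methylene bridge shields the other face) places the dienyl group syn to C1=C10, as the key step requires.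

Step 8
Reactants: 14 carbinol methyl ester
Product: 15 diol with tertiary C7 hydroxyl and primary C19 hydroxyl
Conditions: LiAlH4, THF, 0 °C
Reagents that add atoms: none
Why: LiAlH4 reduces the hindered methyl ester to the primary alcohol while ketal, enol ether, silyl ether and diene are inert; doing this before the key step avoids any later hydride reduction of an ester beside ketones.

Step 9
Reactants: 15 diol
Product: 16 tertiary carbinol with C19 tert-butyldiphenylsilyl ether and C20 tert-butyldimethylsilyl ether
Conditions: t-BuPh2SiCl, imidazole, DMF, rt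
Reagents that add atoms: tert-butyldiphenylsilyl chloride, CC(C)(C)[Si](Cl)(c1ccccc1)c1ccccc1
Why: Silylation is selective for the primary hydroxyl; the tertiary carbinol stays free for step 10, and the tert-butyldiphenylsilyl ether will outlast the acid and fluoride steps that later free C20.

Step 10
Reactants: 16 bicyclo[2.2.2]octenyl cyclohexadienyl carbinol
Product: 19 cis-fused tricyclic trimethylsilyl enol ether (C7 OSiMe3 and C7=C8; C1 methyl enol ether; C12=C13), via potassium alkoxide 17 (not isolated), via potassium enolate 18 (not isolated)
Conditions: KH, 18-crown-6, THF, 0 °C to rt; then Me3SiCl, Et3N, −78 °C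
Reagents that add atoms: chlorotrimethylsilane, C[Si](C)(C)Cl
Why: Anionic oxy-Cope rearrangement: KH with 18-crown-6 gives the free potassium alkoxide 17, whose C7–C2 bond is weakened by the oxyanion and breaks as C9 of the dienyl group bonds to C10 of the enol ether bridge in a concerted [3,3] shift, and the enolate 18 is silylated on oxygen. The closest known reaction type is the rearrangement of 2-alkenylbicyclo[2.2.2]oct-5-en-2-ols, adducts of masked o-benzoquinones included, to cis-fused octalones. Ring B (C5, C6, C7, C8, C9, C10) is closed by the C9–C10 bond within the six-atom array C9, C8, C7, C2, C1, C10 while the bicyclooctene opens to ring A, a ring expansion and not a separate cyclisation. C10 is set because C9 can reach only the face of the C1=C10 bridge that looks at the carbinol bridge, the face that also carries C6 on C5, so the A/B fusion is cis with C20 and H5 on the same side. C9 is set by the boat geometry that the bicycle enforces together with the cis ring double bond of the diene, which places H9 on the face of C20 and H5. The step needs the dienyl group syn to the enol ether bridge, which step 7 provides. It also needs the [3,3] path to win over [1,3] shift or fragmentation, which the rigid syn arrangement and the crown ether favour. The C6 ketal leaves C8 as the only enolate position, and the doubly allylic CH2 groups are not acidic enough for KH.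

Step 11
Reactants: 19 tricyclic silyl enol ether; 20 2,3-dibromopropene
Product: 22 tricyclic C7 ketone with a 2-bromoallyl group on C8 cis to H9, via lithium enolate 21 (not isolated)
Conditions: MeLi, THF, 0 °C; then HMPA, 20, −78 to 0 °C
Reagents that add atoms: none
Why: Methyllithium cleaves the silyl enol ether to the lithium enolate 21, which can be alkylated only at C8 because C6 is a ketal (enolate alkylation with an allylic bromide forming a ring-fusion quaternary centre). In the cis-fused enolate the upper face of C8 is screened 1,3 by C1 of ring A and by an axial C6 methoxy group, so the electrophile should enter on the face of H9, H5 and C20, giving the cis B/C fusion with C15 syn to H9.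

Step 12
Reactants: 22 C8 2-bromoallyl ketone
Product: 23 tetracyclic ketone with ring D closed (C16=C17 exocyclic alkene, C6 ketal, C1 methyl enol ether)
Conditions: Bu3SnH, AIBN, PhH, 80 °C
Reagents that add atoms: none
Why: The tin radical abstracts bromine and the C16 vinyl radical closes 5-exo-trig onto C13 of the ring C alkene (vinyl radical cyclisation to a bicyclo[3.2.1]octane), the C12 radical then taking hydrogen from the stannane. The bridge can form only on the face of ring C that carries C15, so C13 follows from C8, and a high stannane concentration suppresses rearrangement to the bicyclo[2.2.2]octane.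

Step 13
Reactants: 23 tetracyclic enol ether ketone
Product: 24 tetracyclic 1,7-diketone with C6 dimethyl ketal
Conditions: aq. oxalic acid, THF, rt
Reagents that add atoms: water, O
Why: A methyl enol ether is hydrolysed by dilute acid far faster than a ketal next to a ketone or a neopentyl silyl ether, so only C1 is unmasked.

Step 14
Reactants: 24 1,7-diketone
Product: 25 C1 alcohol with hydroxyl cis to C9 and C6, C7 ketone unchanged
Conditions: LiBH(s-Bu)3, THF, −78 °C; aq. NH4Cl
Reagents that add atoms: none
Why: The C7 ketone lies between a quaternary carbon and a ketal carbon and should not react with the bulky hydride. C1 is reduced from the convex face of the cis-fused A/B system (the face of C20 and H5), the concave face being closed by C9 and C6, which puts the C1 hydroxyl cis to C9 and C6 as in the target.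

Step 15
Reactants: 25 C1 alcohol
Product: 26 C1 acetate
Conditions: Ac2O, DMAP, pyridine, CH2Cl2, rt
Reagents that add atoms: acetic anhydride, CC(=O)OC(C)=O
Why: Acylation of the hindered secondary alcohol under 4-dimethylaminopyridine catalysis installs the C1 acetate of the target before any step in which a free C1 hydroxyl could compete with C20 for the C7 acyl group.

Step 16
Reactants: 26 C1 acetate with C6 ketal
Product: 27 C7 ketone with C6 methylene
Conditions: SmI2 (excess), THF–MeOH, −78 to 0 °C
Reagents that add atoms: none
Why: Samarium diiodide reduces ketones bearing α-alkoxy groups by electron transfer to the carbonyl and loss of alkoxide, twice here, leaving CH2 at C6. Acetate, silyl ethers and the 1,1-disubstituted alkene are inert, and the ketal has by now served as blocking group.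

Step 17
Reactants: 27 C6-methylene ketone
Product: 28 C6=C7 trimethylsilyl enol ether
Conditions: Me3SiOTf, Et3N, CH2Cl2, 0 °C
Reagents that add atoms: trimethylsilyl trifluoromethanesulfonate, C[Si](C)(C)OS(=O)(=O)C(F)(F)F
Why: Soft enolisation with a silyl triflate and an amine gives the only possible enol silane (C8 is quaternary) without the strong base that would endanger the acetate.

Step 18
Reactants: 28 C6=C7 silyl enol ether
Product: 31 C6-hydroxy C7 ketone with free C20 hydroxyl, via silyloxy epoxide 29 (not isolated), via silyloxy ketone 30 (not isolated)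
Conditions: dimethyldioxirane, acetone–CH2Cl2, −78 to −40 °C; then aq. HF, MeCN, 0 °C
Reagents that add atoms: dimethyldioxirane, CC1(C)OO1
Why: Rubottom oxidation: the electron-rich silyl enol ether is epoxidised much faster than the exocyclic methylene, from the face of H5, and the epoxide 29 rearranges with silyl transfer to the α-silyloxy ketone 30. Aqueous HF then removes the trimethylsilyl group and the C20 tert-butyldimethylsilyl ether but not the tert-butyldiphenylsilyl ether; the configuration at C6 is of no consequence.

Step 19
Reactants: 31 C6-hydroxy C7 ketone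
Product: 32 spirolactone aldehyde (C7–O–C20 lactone, C6 aldehyde)
Conditions: Pb(OAc)4, CH2Cl2, 0 °C
Reagents that add atoms: none
Why: Lead tetraacetate cleaves the α-hydroxy ketone as a glycol equivalent: the C20 hydroxyl adds to the C7 carbonyl (2-oxabicyclo[2.2.2]octane hemiketal) and the C6–C7 bond breaks, so C7 leaves as the six-membered lactone and C6 as the aldehyde, the same oxidative cut that turns 7,20-epoxy-ent-kauranes into spirolactones. No stereocentre is touched, and C5 should not epimerise under these cold, non-basic conditions.

Step 20
Reactants: 32 spirolactone aldehyde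
Product: 33 spirolactone with primary C6 alcohol
Conditions: NaBH4, MeOH–THF, −20 °C
Reagents that add atoms: none
Why: Sodium borohydride reduces the aldehyde at low temperature without attacking lactone or acetate, and removes the carbonyl group that would let C5 epimerise.

Step 21
Reactants: 33 C6 alcohol
Product: 34 C1,C6-diacetate
Conditions: Ac2O, DMAP, pyridine, CH2Cl2, rt
Reagents that add atoms: acetic anhydride, CC(=O)OC(C)=O
Why: Acetylation of the primary alcohol gives the second acetate of the target; the C19 oxygen is still silylated, so the three hydroxyl groups stay differentiated.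

Step 22
Reactants: 34 diacetate with exocyclic alkene
Product: 35 C15 allylic alcohol
Conditions: SeO2 (cat.), t-BuOOH, CH2Cl2, rt
Reagents that add atoms: tert-butyl hydroperoxide, CC(C)(C)OO
Why: Selenium dioxide with tert-butyl hydroperoxide oxidises the C15 methylene of the exocyclic alkene by an ene reaction and [2,3]-sigmatropic shift (allylic oxidation), the standard entry to 15-oxygenated ent-kaur-16-enes. The bridgehead C13 cannot react, and the exo alcohol drawn is the expected epimer.

Step 23
Reactants: 35 C15 allylic alcohol
Product: 36 C15 ketone (α-methylene ketone) with C19 silyl ether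
Conditions: Dess–Martin periodinane, NaHCO3, CH2Cl2, rt
Reagents that add atoms: none
Why: Dess–Martin oxidation of the allylic alcohol gives the α-methylene ketone under buffered, non-basic conditions that enone, acetates and lactone tolerate.

Step 24
Reactants: 36 enone silyl ether
Product: 37 target (CNP0370815.4)
Conditions: HF·pyridine, THF, 0 °C to rt
Reagents that add atoms: none
Why: HF·pyridine cleaves the last silyl ether without base, so the enone is not attacked by nucleophiles and neither acetate should migrate to the freed C19 hydroxyl.

Compound list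

1 | buta-1,3-diene | C=CC=C | starting material
2 | 2-ethynyl-4,4,5,5-tetramethyl-1,3,2-dioxaborolane | C#CB1OC(C)(C)C(C)(C)O1 | starting material
3 | 2-(cyclohexa-1,4-dien-1-yl)-4,4,5,5-tetramethyl-1,3,2-dioxaborolane | CC1(C)OB(C2=CCC=CC2)OC1(C)C | intermediate
4 | 1-iodocyclohexa-1,4-diene | IC1=CCC=CC1 | intermediate
5 | 4-hydroxy-2,5-dimethoxybenzaldehyde | COc1cc(C=O)c(OC)cc1O | starting material
6 | 4-(hydroxymethyl)-2,5-dimethoxyphenol | COc1cc(CO)c(OC)cc1O | intermediate
7 | 4-[(tert-butyldimethylsilyloxy)methyl]-2,5-dimethoxyphenol | COc1cc(CO[Si](C)(C)C(C)(C)C)c(OC)cc1O | intermediate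
8 | methyl methacrylate | C=C(C)C(=O)OC | starting material
9 | 4-[(tert-butyldimethylsilyloxy)methyl]-3,6,6-trimethoxycyclohexa-2,4-dien-1-one (masked o-benzoquinone) | COC1=CC(=O)C(OC)(OC)C=C1CO[Si](C)(C)C(C)(C)C | intermediate
10 | racemic methyl 6-[(tert-butyldimethylsilyloxy)methyl]-5,7,7-trimethoxy-2-methyl-8-oxobicyclo[2.2.2]oct-5-ene-2-carboxylate, ester syn to the enol ether bridge | O=C1C(OC)(OC)[C@H]2C(CO[Si](C)(C)C(C)(C)C)=C(OC)[C@@H]1C[C@]2(C)C(=O)OC.O=C1C(OC)(OC)[C@@H]2C(CO[Si](C)(C)C(C)(C)C)=C(OC)[C@H]1C[C@@]2(C)C(=O)OC | intermediate
11 | the same bicyclo[2.2.2]octenone ester as single enantiomer (C4 and C5 as in the target) | O=C1C(OC)(OC)[C@H]2C(CO[Si](C)(C)C(C)(C)C)=C(OC)[C@@H]1C[C@]2(C)C(=O)OC | intermediate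
12 | cyclohexa-1,4-dien-1-yllithium | [Li]C1=CCC=CC1 | intermediate
13 | (cyclohexa-1,4-dien-1-yl)cerium dichloride | Cl[Ce](Cl)C1=CCC=CC1 | intermediate
14 | tertiary carbinol methyl ester: C7 bears OH (over the C3–C4 bridge) and the cyclohexa-1,4-dienyl group (syn to the C1=C10 enol ether bridge) | O[C@]1(C3=CCC=CC3)C(OC)(OC)[C@H]2C(CO[Si](C)(C)C(C)(C)C)=C(OC)[C@@H]1C[C@]2(C)C(=O)OC | intermediate
15 | diol: C7 tertiary carbinol and C19 primary alcohol | O[C@]1(C3=CCC=CC3)C(OC)(OC)[C@H]2C(CO[Si](C)(C)C(C)(C)C)=C(OC)[C@@H]1C[C@]2(C)CO | intermediate
16 | oxy-Cope precursor: C7 tertiary carbinol, C19 tert-butyldiphenylsilyl ether, C20 tert-butyldimethylsilyl ether | O[C@]1(C3=CCC=CC3)C(OC)(OC)[C@H]2C(CO[Si](C)(C)C(C)(C)C)=C(OC)[C@@H]1C[C@]2(C)CO[Si](c4ccccc4)(c5ccccc5)C(C)(C)C | intermediate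
17 | potassium alkoxide of 16 | [K+].[O-][C@]1(C3=CCC=CC3)C(OC)(OC)[C@H]2C(CO[Si](C)(C)C(C)(C)C)=C(OC)[C@@H]1C[C@]2(C)CO[Si](c4ccccc4)(c5ccccc5)C(C)(C)C | intermediate
18 | potassium C7 enolate of the cis-fused tricycle | [K+].[O-]C1=C2CC=CC[C@H]2[C@@]3(CO[Si](C)(C)C(C)(C)C)C(OC)=CC[C@](C)(CO[Si](c4ccccc4)(c5ccccc5)C(C)(C)C)[C@H]3C1(OC)OC | intermediate
19 | cis-fused tricyclic trimethylsilyl enol ether (C7=C8, C1=C2 methyl enol ether, C12=C13, C6 dimethyl ketal; H5, H9 and C20 on one face) | C[Si](C)(C)OC1=C2CC=CC[C@H]2[C@@]3(CO[Si](C)(C)C(C)(C)C)C(OC)=CC[C@](C)(CO[Si](c4ccccc4)(c5ccccc5)C(C)(C)C)[C@H]3C1(OC)OC | intermediate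
20 | 2,3-dibromopropene | C=C(Br)CBr | starting material
21 | lithium C7 enolate of the tricycle | [Li+].[O-]C1=C2CC=CC[C@H]2[C@@]3(CO[Si](C)(C)C(C)(C)C)C(OC)=CC[C@](C)(CO[Si](c4ccccc4)(c5ccccc5)C(C)(C)C)[C@H]3C1(OC)OC | intermediate
22 | tricyclic C7 ketone with 2-bromoallyl on C8, cis to H9 | C=C(Br)C[C@]12CC=CC[C@H]1[C@@]3(CO[Si](C)(C)C(C)(C)C)C(OC)=CC[C@](C)(CO[Si](c4ccccc4)(c5ccccc5)C(C)(C)C)[C@H]3C(OC)(OC)C2=O | intermediate
23 | tetracyclic C7 ketone with bicyclo[3.2.1]octane rings C/D, exocyclic C16=C17, C6 ketal, C1 methyl enol ether | C=C1C[C@]23C[C@H]1CC[C@H]2[C@@]4(CO[Si](C)(C)C(C)(C)C)C(OC)=CC[C@](C)(CO[Si](c5ccccc5)(c6ccccc6)C(C)(C)C)[C@H]4C(OC)(OC)C3=O | intermediate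
24 | tetracyclic C1,C7-diketone with C6 ketal | C=C1C[C@]23C[C@H]1CC[C@H]2[C@@]4(CO[Si](C)(C)C(C)(C)C)C(=O)CC[C@](C)(CO[Si](c5ccccc5)(c6ccccc6)C(C)(C)C)[C@H]4C(OC)(OC)C3=O | intermediate
25 | C1 alcohol (OH cis to C9 and C6), C7 ketone | C=C1C[C@]23C[C@H]1CC[C@H]2[C@@]4(CO[Si](C)(C)C(C)(C)C)[C@@H](O)CC[C@](C)(CO[Si](c5ccccc5)(c6ccccc6)C(C)(C)C)[C@H]4C(OC)(OC)C3=O | intermediate
26 | C1 acetate, C6 ketal, C7 ketone | C=C1C[C@]23C[C@H]1CC[C@H]2[C@@]4(CO[Si](C)(C)C(C)(C)C)[C@@H](OC(C)=O)CC[C@](C)(CO[Si](c5ccccc5)(c6ccccc6)C(C)(C)C)[C@H]4C(OC)(OC)C3=O | intermediate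
27 | C1 acetate, C6 methylene, C7 ketone | C=C1C[C@]23C[C@H]1CC[C@H]2[C@@]4(CO[Si](C)(C)C(C)(C)C)[C@@H](OC(C)=O)CC[C@](C)(CO[Si](c5ccccc5)(c6ccccc6)C(C)(C)C)[C@H]4CC3=O | intermediate
28 | C6=C7 trimethylsilyl enol ether | C=C1C[C@]23C[C@H]1CC[C@H]2[C@@]4(CO[Si](C)(C)C(C)(C)C)[C@@H](OC(C)=O)CC[C@](C)(CO[Si](c5ccccc5)(c6ccccc6)C(C)(C)C)[C@H]4C=C3O[Si](C)(C)C | intermediate
29 | C6,C7 epoxide with trimethylsilyloxy on C7, epoxide oxygen on the face of H5 | C=C1C[C@]23C[C@H]1CC[C@H]2[C@@]4(CO[Si](C)(C)C(C)(C)C)[C@@H](OC(C)=O)CC[C@](C)(CO[Si](c5ccccc5)(c6ccccc6)C(C)(C)C)[C@H]4[C@@H]7O[C@@]73O[Si](C)(C)C | intermediate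
30 | C6 trimethylsilyloxy C7 ketone with C20 silyl ether | C=C1C[C@]23C[C@H]1CC[C@H]2[C@@]4(CO[Si](C)(C)C(C)(C)C)[C@@H](OC(C)=O)CC[C@](C)(CO[Si](c5ccccc5)(c6ccccc6)C(C)(C)C)[C@H]4[C@H](O[Si](C)(C)C)C3=O | intermediate
31 | C6-hydroxy C7 ketone with free C20 hydroxyl, C1 acetate, C19 silyl ether | C=C1C[C@]23C[C@H]1CC[C@H]2[C@@]4(CO)[C@@H](OC(C)=O)CC[C@](C)(CO[Si](c5ccccc5)(c6ccccc6)C(C)(C)C)[C@H]4[C@H](O)C3=O | intermediate
32 | spirolactone aldehyde (C7–O–C20 lactone, C6 aldehyde, C1 acetate) | C=C1C[C@]23C[C@H]1CC[C@H]2[C@@]1(COC3=O)[C@@H](OC(C)=O)CC[C@](C)(CO[Si](c4ccccc4)(c5ccccc5)C(C)(C)C)[C@H]1C=O | intermediate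
33 | spirolactone with C6 primary alcohol | C=C1C[C@]23C[C@H]1CC[C@H]2[C@@]1(COC3=O)[C@@H](OC(C)=O)CC[C@](C)(CO[Si](c4ccccc4)(c5ccccc5)C(C)(C)C)[C@H]1CO | intermediate
34 | spirolactone C1,C6-diacetate with exocyclic alkene | C=C1C[C@]23C[C@H]1CC[C@H]2[C@@]1(COC3=O)[C@@H](OC(C)=O)CC[C@](C)(CO[Si](c4ccccc4)(c5ccccc5)C(C)(C)C)[C@H]1COC(C)=O | intermediate
35 | C15 allylic alcohol (exo hydroxyl) | C=C1[C@H](O)[C@]23C[C@H]1CC[C@H]2[C@@]1(COC3=O)[C@@H](OC(C)=O)CC[C@](C)(CO[Si](c4ccccc4)(c5ccccc5)C(C)(C)C)[C@H]1COC(C)=O | intermediate
36 | C15 ketone with exocyclic methylene, C19 tert-butyldiphenylsilyl ether | C=C1C(=O)[C@]23C[C@H]1CC[C@H]2[C@@]1(COC3=O)[C@@H](OC(C)=O)CC[C@](C)(CO[Si](c4ccccc4)(c5ccccc5)C(C)(C)C)[C@H]1COC(C)=O | intermediate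
37 | CNP0370815.4 | C=C1C(=O)[C@]23C[C@H]1CC[C@H]2[C@@]1(COC3=O)[C@@H](OC(C)=O)CC[C@](C)(CO)[C@H]1COC(C)=O | target

Total step count: 24. Longest linear sequence: 22 steps (5 to 37, steps 3 to 24); steps 1 and 2 make the side-chain reagent 4.

Least certain steps

Step 10 (key step). The C9–C10 bond has to form at a fully substituted alkene carbon. The most likely failure is a [3,3] shift slow enough for the alkoxide to fragment or undergo a [1,3] shift, or for the base to isomerise or aromatise the diene. Fallback: it sets out from 16, which is silylated on the tertiary oxygen with N-(trimethylsilyl)imidazole to the trimethylsilyl ether F1. F1 is heated without base in degassed 1,2-dichlorobenzene at about 220 °C. The neutral siloxy-Cope rearrangement passes through the same boat array and gives the silyl enol ether directly, so the route is rejoined at 19.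

Step 5. The cycloaddition may follow the dienone carbonyl, as unsubstituted masked o-benzoquinones do, and put the quaternary carbon next to C2; the endo preference of the methacrylate may also be incomplete. Fallback: it sets out from 7. Compound 9 is isolated after the oxidation and treated at −78 °C with the cerium reagent 13 (from 4 as in step 7), which adds to the carbonyl to give the racemic dienol F2. In F2 the diene is no longer conjugated to a carbonyl group, so only the 2-methoxy group directs. Methacrylate 8 (toluene, 100 °C) should then add with its CH2 at C2 and from the face opposite the dienyl group to give the racemic carbinol F3. Chromatography on the chiral phase gives 14, where the route is rejoined.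

Step 7. The lithiodiene may be lost by proton transfer from its doubly allylic CH2 groups, or so hindered an alkenyl metal may add too slowly to the ketal-flanked ketone. Fallback: it sets out from 11. Ethynylmagnesium bromide with CeCl3 adds the small alkyne from the same face to give the ethynyl carbinol F4. The cyclohexa-1,4-diene ring is then built on the alkyne with 1 under the cobalt conditions of step 1, returning to 14.

Step 11. The hindered tetrasubstituted enolate may be alkylated on oxygen, or face selectivity may erode in a transition state that has to be boat-like. Fallback: it sets out from 19. The potassium enolate 18 is regenerated with KOt-Bu and alkylated on oxygen on purpose (18-crown-6, HMPA, 20) to give the 2-bromoallyl enol ether F5. Claisen rearrangement in xylene at 140 °C transfers the allyl group to C8 through a cyclic transition state on the open face of H9, and the route is rejoined at 22.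

Step 19. The C20 hydroxyl may fail to capture the C7 acyl group and instead close a five-membered lactol on the new C6 aldehyde, so that lactone and aldehyde are not formed cleanly. Fallback: it sets out from 28. Rubottom oxidation with a citric acid work-up keeps the C20 silyl ether and gives the α-hydroxy ketone F6. Pb(OAc)4 in methanol–benzene cleaves F6 to the aldehyde methyl ester F7; NaBH4 gives the alcohol F8 and Ac2O the acetate F9. Aqueous HF in acetonitrile then frees the C20 hydroxyl, which closes the lactone on warming with pyridinium p-toluenesulfonate in toluene, and the route is rejoined at 34.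

Further compounds

F1 | step 10 | trimethylsilyl ether of carbinol 16 | C[Si](C)(C)O[C@]1(C3=CCC=CC3)C(OC)(OC)[C@H]2C(CO[Si](C)(C)C(C)(C)C)=C(OC)[C@@H]1C[C@]2(C)CO[Si](c4ccccc4)(c5ccccc5)C(C)(C)C
F2 | step 5 | racemic 4-[(tert-butyldimethylsilyloxy)methyl]-1-(cyclohexa-1,4-dien-1-yl)-3,6,6-trimethoxycyclohexa-2,4-dien-1-ol | O[C@]1(C2=CCC=CC2)C=C(OC)C(CO[Si](C)(C)C(C)(C)C)=CC1(OC)OC.O[C@@]1(C2=CCC=CC2)C=C(OC)C(CO[Si](C)(C)C(C)(C)C)=CC1(OC)OC
F3 | step 5 | racemic carbinol methyl ester (racemate of 14) | O[C@]1(C3=CCC=CC3)C(OC)(OC)[C@H]2C(CO[Si](C)(C)C(C)(C)C)=C(OC)[C@@H]1C[C@]2(C)C(=O)OC.O[C@@]1(C3=CCC=CC3)C(OC)(OC)[C@@H]2C(CO[Si](C)(C)C(C)(C)C)=C(OC)[C@H]1C[C@@]2(C)C(=O)OC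
F4 | step 7 | ethynyl carbinol methyl ester (ethynyl on C7 syn to the enol ether bridge) | O[C@]1(C#C)C(OC)(OC)[C@H]2C(CO[Si](C)(C)C(C)(C)C)=C(OC)[C@@H]1C[C@]2(C)C(=O)OC
F5 | step 11 | 2-bromoallyl enol ether of the tricyclic C7 ketone | C=C(Br)COC1=C2CC=CC[C@H]2[C@@]3(CO[Si](C)(C)C(C)(C)C)C(OC)=CC[C@](C)(CO[Si](c4ccccc4)(c5ccccc5)C(C)(C)C)[C@H]3C1(OC)OC
F6 | step 19 | C6-hydroxy C7 ketone with C20 tert-butyldimethylsilyl ether | C=C1C[C@]23C[C@H]1CC[C@H]2[C@@]4(CO[Si](C)(C)C(C)(C)C)[C@@H](OC(C)=O)CC[C@](C)(CO[Si](c5ccccc5)(c6ccccc6)C(C)(C)C)[C@H]4[C@H](O)C3=O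
F7 | step 19 | seco aldehyde methyl ester (C7 methyl ester on C8, C6 aldehyde, C20 silyl ether) | C=C1C[C@]2(C(=O)OC)C[C@H]1CC[C@H]2[C@@]3(CO[Si](C)(C)C(C)(C)C)[C@@H](OC(C)=O)CC[C@](C)(CO[Si](c4ccccc4)(c5ccccc5)C(C)(C)C)[C@H]3C=O
F8 | step 19 | seco methyl ester with C6 primary alcohol | C=C1C[C@]2(C(=O)OC)C[C@H]1CC[C@H]2[C@@]3(CO[Si](C)(C)C(C)(C)C)[C@@H](OC(C)=O)CC[C@](C)(CO[Si](c4ccccc4)(c5ccccc5)C(C)(C)C)[C@H]3CO
F9 | step 19 | seco methyl ester C1,C6-diacetate with C20 silyl ether | C=C1C[C@]2(C(=O)OC)C[C@H]1CC[C@H]2[C@@]3(CO[Si](C)(C)C(C)(C)C)[C@@H](OC(C)=O)CC[C@](C)(CO[Si](c4ccccc4)(c5ccccc5)C(C)(C)C)[C@H]3COC(C)=O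
A1 | alternative 1 | bicyclo[3.2.1]octenone β-keto ester (tert-butyl ester on C16, C11=C12 alkene) | CC(C)(C)OC(=O)[C@@H]1C(=O)[C@]23C[C@H]1C=C[C@H]2[C@@]1(COC3=O)[C@@H](OC(C)=O)CC[C@](C)(CO[Si](c4ccccc4)(c5ccccc5)C(C)(C)C)[C@H]1COC(C)=O
A2 | alternative 2 | spiro lactone enone (C1 ketone, C2=C3 alkene) | C=C1C[C@]23C[C@H]1CC[C@H]2[C@@]1(COC3=O)C(=O)C=C[C@](C)(COCc4ccc(OC)cc4)[C@H]1CO[Si](C)(C)C(C)(C)C
A3 | alternative 3 | tetracyclic siloxane cycloadduct (C8 acetyl, C12=C13 alkene, silicon on C11) | CC(=O)[C@]23CC=C[C@H]4[C@H]2[C@@]1(COC3=O)[C@@H](O[Si](C)(C)C(C)(C)C)CC[C@](C)(COCc5ccc(OC)cc5)[C@H]1CO[Si]4(C)C
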